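## Structural features

Lespeflorin C4 is an open-chain α-hydroxy dihydrochalcone: two benzene rings joined by the chain C(=O)–C(α)H(OH)–C(β)H2, with no ring besides the two arenes. Ring A (C1 acyl, C2 methoxy, C4 hydroxy, C5 prenyl) sits on the ketone carbon and ring B (4-methoxyphenyl) on C(β). C(α) is the only stereocentre and is S (priorities O > C=O > CH2Ar > H). It has no stereogenic neighbour, so the stereochemical problem is purely one of absolute control. The fragile parts are the α-ketol (enolisation with racemisation, α-ketol shift, retro-benzoin cleavage, oxidation to the 1,2-dione) and the prenyl olefin ortho to a free phenol (acid closes a 2,2-dimethylchroman; halonium and mercury electrophiles attack the trisubstituted double bond). The real difficulty is twofold: forming the C(=O)–C(α) bond together with the S carbinol and keeping it intact, and placing the prenyl group at C5 of ring A and not at C3, which phenoxide C-alkylation cannot guarantee. The key step exploits the fact that the ring A carbonyl carbon and C(α) are both carbonyl-derived carbons (an aroyl unit and the formyl carbon of a ring B arylacetaldehyde), so reversing the polarity of the aroyl carbon joins them in one addition that also creates the stereocentre. In the silylated adduct the ring A pattern and the priority order at C(α) are those of the target, so the S descriptor passes unchanged through the final deprotection; the structures of the key-step precursor and product are consistent with the target on these points.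

## Logic of the disconnections

13 to 12: the two O–H groups of 13 are traced back to two O–Si bonds in 12, one at C(α) and one at C4 of ring A. The cut is placed there because the bond-forming step releases the carbinol already silylated, and the phenol must stay capped through the organolithium and basic steps. Nothing is gained in skeleton, but the α-ketol and the ortho-prenyl phenol are absent from every step except the last. The forward step must remove both silyl groups without base strong enough to enolise the ketol and without acid strong enough to close a chroman.

12 to 9 and 11: the C(=O)–C(α) bond is cut. This is the only bond joining the two halves and it ends at the only stereocentre, so cutting it splits 12 into two achiral pieces of similar size. The forward step must turn the acyl carbon of 9 into a nucleophile, add it to 11 with control of the aldehyde face, and avoid enolising 11.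

11 to 10: no skeletal bond is cut; the formyl group is traced to a primary alcohol. The reason is stability, since 11 enolises and self-condenses on storage while 10 is a shelf reagent. The forward oxidation must stop at the aldehyde and deliver it free of acid or base.

9 to 8 to 6 (through 7): the C=O of 9 is traced to the dithioacetal carbon of 8, and the C–Si bond of 8 is then cut to give 6 by way of its carbanion 7. This makes the silicon arrive as an electrophile at a masked acyl anion, the most dependable way to an aroyl triethylsilane. The forward unmasking must spare the prenyl olefin and the electron-rich ring, which rules out halonium, mercury and hypervalent iodine reagents.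

6 to 5: the two C–S bonds are cut back to a formyl group. An aryl aldehyde is the simplest carrier of the future acyl carbon. The forward thioacetalisation needs a Lewis acid mild enough for the olefin and the aryl silyl ether.

5 to 3 and 4: the bond between C5 of ring A and the prenyl CH2 is cut. Cutting here places the side chain where a halogen stands, so the C3/C5 ambiguity of direct phenol prenylation never arises. The forward coupling must transfer the prenyl group without allylic transposition and without fluoride.

3 to 2 to 1: the O–Si bond and then the C5–I bond are cut, leading to 1, which already holds the formyl, methoxy and hydroxy groups in the right places. The forward iodination must go to C5 and not to C3.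

## Other disconnections considered

Alternative 1: The cut runs through ring A at C1–C2 and C5–C6. In the forward direction the diene (3Z)-1,1-dimethoxy-7-methyl-3-(trimethylsilyloxy)octa-1,3,6-triene A1 would add to the terminal ynone (S)-4-(tert-butyldimethylsilyloxy)-5-(4-methoxyphenyl)pent-1-yn-3-one A2 in a Diels–Alder reaction. The prenyl-bearing diene terminus would bond to the alkyne CH, and aromatisation by 1,4-elimination of one methoxy group and loss of the enol silyl group would give (S)-2-(tert-butyldimethylsilyloxy)-1-[4-hydroxy-2-methoxy-5-(3-methylbut-2-en-1-yl)phenyl]-3-(4-methoxyphenyl)propan-1-one A3.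
- In its favour: all four ring A substituents are placed by the polarity of the cycloaddition, with no halogenation or cross-coupling. On regiocontrol of ring A this is the equal of the chosen plan, and arguably better. The stereocentre would come from the chiral pool, so no catalyst-controlled step is needed.
- Against it: A2 carries its stereocentre next to a very electron-poor ynone carbonyl, where heat and the acid or base used for aromatisation invite enolisation. A1 is hydrolytically sensitive, and its substituted terminus slows the cycloaddition and needs defined geometry. Both partners need several steps each.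
- Comparison: the mechanism is pericyclic rather than anionic and forms two bonds and a ring. The stereocentre is only carried, not made, and it is carried through harsher conditions than anything 12 meets. The step count would be clearly higher than nine, and A3 still needs a desilylation, as 12 does.

Alternative 2: The cut is the bond between C1 of ring A and the carbonyl carbon. Forward, [4-bromo-5-methoxy-2-(3-methylbut-2-en-1-yl)phenoxy](tert-butyl)dimethylsilane A4 would undergo bromine–lithium exchange to the aryllithium A5. A5 would add to the amide (S)-2-(tert-butyldimethylsilyloxy)-N-methoxy-3-(4-methoxyphenyl)-N-methylpropanamide A6 to give the bis-silyl ketone (S)-2-(tert-butyldimethylsilyloxy)-1-[4-(tert-butyldimethylsilyloxy)-2-methoxy-5-(3-methylbut-2-en-1-yl)phenyl]-3-(4-methoxyphenyl)propan-1-one A7.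
- In its favour: acylation of an aryllithium by an N-methoxy-N-methylamide is among the most dependable ketone syntheses. The configuration would be bought from the amino acid chiral pool (diazotisation with retention, amidation, silylation), which makes this alternative better than the chosen plan in certainty of absolute configuration. Its step count is equal or slightly lower.
- Against it: the C(α)–H of A6 lies between an amide carbonyl and a silyloxy group, and A5 is a strong, chelated base, so deprotonation would compete with addition and erode enantiopurity. The tetrahedral intermediate is crowded between the ortho-methoxy group and the α-silyloxy group. A4 still needs the regioselective C5 prenylation, and a stoichiometric cryogenic organolithium is required.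
- Comparison: the chosen plan makes the same connection one bond further along. It forms bond and stereocentre together with a catalytic controller, and it never exposes the stereocentre to a stoichiometric strong base. In return it depends on catalyst enantioselectivity with an enolisable aldehyde, which is less secure than a chiral-pool centre.

Alternative 3: The cut is the C(α)–O bond; no skeletal bond is made. Forward, the ketone 1-[4-(tert-butyldimethylsilyloxy)-2-methoxy-5-(3-methylbut-2-en-1-yl)phenyl]-3-(4-methoxyphenyl)propan-1-one A8 would be converted into its sodium (Z)-enolate A9. A9 would take oxygen from an enantiopure camphor-derived N-sulfonyloxaziridine to give (S)-1-[4-(tert-butyldimethylsilyloxy)-2-methoxy-5-(3-methylbut-2-en-1-yl)phenyl]-2-hydroxy-3-(4-methoxyphenyl)propan-1-one A10.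
- In its favour: A8 is a robust, storable ketone assembled by conventional carbon–carbon chemistry, whereas 9 and 11 are both sensitive; on handling of intermediates this alternative is the better one. The oxidant leaves the prenyl olefin alone, and reagent-controlled hydroxylation of Z-enolates of aryl alkyl ketones is an established process.
- Against it: the stereo-defining step builds no skeleton, so every carbon–carbon bond costs a separate step and the linear sequence grows. The chiral reagent is stoichiometric. A10 is released as a free α-ketol alkoxide into a basic medium, where racemisation, over-oxidation and addition of the enolate to the sulfonimine by-product can occur. The ortho-methoxy group twists the aryl ketone and may weaken facial discrimination.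
- Comparison: the chosen plan releases the carbinol as a silyl ether, uses a catalytic controller and merges bond and stereocentre formation. Both plans end with one fluoride deprotection, so they are equal on that point.

Key step: step 8

Assumption: the (R,R) antipode of the TADDOL-type phosphite is taken as the one that leads to the S carbinol. The sense of induction must be confirmed on the first run; if it proves opposite, the (S,S) antipode is used in the same way. The phosphite is prepared separately and is not counted among the steps.

Step 1
Reactants: 1 4-hydroxy-2-methoxybenzaldehyde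
Product: 2 4-hydroxy-5-iodo-2-methoxybenzaldehyde
Conditions: NIS (1.0 equiv), TFA (cat.), MeCN, 0 °C to rt, dark
Reagents that add atoms: N-iodosuccinimide, O=C1CCC(=O)N1I
Why: Electrophilic aromatic iodination under mildly acidic conditions; C5 is ortho to the hydroxyl, para to the methoxyl and has a hydrogen neighbour, whereas C3 is wedged between both oxygen substituents, and the formyl group is meta to both sites and does not discriminate. One equivalent of reagent limits double iodination.

Step 2
Reactants: 2 4-hydroxy-5-iodo-2-methoxybenzaldehyde
Product: 3 5-iodo-2-methoxy-4-(triisopropylsilyloxy)benzaldehyde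
Conditions: TIPSCl, imidazole, DMF, rt
Reagents that add atoms: chlorotriisopropylsilane, CC(C)[Si](Cl)(C(C)C)C(C)C
Why: Imidazole-promoted silylation of an acidic phenol; the triisopropylsilyl ether is chosen because it should withstand n-BuLi, MeI/CaCO3 and the lithium phosphite and still leave with fluoride in the last step.

Step 3
Reactants: 3 5-iodo-2-methoxy-4-(triisopropylsilyloxy)benzaldehyde; 4 tributyl(3-methylbut-2-en-1-yl)stannane
Product: 5 2-methoxy-5-(3-methylbut-2-en-1-yl)-4-(triisopropylsilyloxy)benzaldehyde
Conditions: Pd(PPh3)4 (5 mol %), DMF (degassed), 90 °C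
Reagents that add atoms: none
Why: Stille coupling: zerovalent palladium inserts into the C5–I bond, the prenyl group is transferred from tin and reductive elimination at the unsubstituted allyl terminus should give the linear 3-methylbut-2-enyl arene. The site of the side chain is fixed by the iodine, and without fluoride or strong base the aldehyde and the aryl silyl ether are tolerated.

Step 4
Reactants: 5 2-methoxy-5-(3-methylbut-2-en-1-yl)-4-(triisopropylsilyloxy)benzaldehyde
Product: 6 2-[2-methoxy-5-(3-methylbut-2-en-1-yl)-4-(triisopropylsilyloxy)phenyl]-1,3-dithiane
Conditions: HS(CH2)3SH (1.2 equiv), BF3·OEt2 (0.3 equiv), CH2Cl2, −20 to 0 °C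
Reagents that add atoms: propane-1,3-dithiol, SCCCS
Why: Lewis acid catalysed dithioacetalisation of an aryl aldehyde; sub-stoichiometric BF3·OEt2 at low temperature should spare the trisubstituted olefin and the aryl silyl ether, and with the phenol capped no chroman can form.

Step 5
Reactants: 6 2-[2-methoxy-5-(3-methylbut-2-en-1-yl)-4-(triisopropylsilyloxy)phenyl]-1,3-dithiane
Product: 8 triethyl{2-[2-methoxy-5-(3-methylbut-2-en-1-yl)-4-(triisopropylsilyloxy)phenyl]-1,3-dithian-2-yl}silane, via 2-lithiodithiane 7 (not isolated)
Conditions: n-BuLi (1.05 equiv), THF, −78 to −30 °C; then Et3SiCl, −78 °C to rt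
Reagents that add atoms: chlorotriethylsilane, CC[Si](Cl)(CC)CC
Why: Corey–Seebach umpolung: the C2–H of a 2-aryl-1,3-dithiane is the most acidic site, and the resulting carbanion 7 is silylated at carbon. The triethylsilyl group is chosen because it later ends up as the triethylsilyl ether of the carbinol.

Step 6
Reactants: 8 triethyl{2-[2-methoxy-5-(3-methylbut-2-en-1-yl)-4-(triisopropylsilyloxy)phenyl]-1,3-dithian-2-yl}silane
Product: 9 [2-methoxy-5-(3-methylbut-2-en-1-yl)-4-(triisopropylsilyloxy)phenyl](triethylsilyl)methanone
Conditions: MeI (excess), CaCO3, MeCN/H2O (9:1), 45 °C, dark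
Reagents that add atoms: water, O
Why: Alkylative dithiane hydrolysis (S-methylation, ring opening to a thionium ion, capture by water) unmasks the acylsilane. The method is non-oxidising and free of mercury and halonium reagents, so the prenyl olefin and the electron-rich ring should stay untouched, and CaCO3 takes up the HI.

Step 7
Reactants: 10 2-(4-methoxyphenyl)ethanol
Product: 11 2-(4-methoxyphenyl)acetaldehyde
Conditions: Dess–Martin periodinane (1.2 equiv), NaHCO3, CH2Cl2, 0 °C to rt; short silica plug, used at once
Reagents that add atoms: none
Why: Dess–Martin oxidation of a primary alcohol stops at the aldehyde under buffered, anhydrous conditions; the enolisable arylacetaldehyde is not stored but taken directly into step 8.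

Step 8
Reactants: 9 [2-methoxy-5-(3-methylbut-2-en-1-yl)-4-(triisopropylsilyloxy)phenyl](triethylsilyl)methanone; 11 2-(4-methoxyphenyl)acetaldehyde
Product: 12 (S)-1-[2-methoxy-5-(3-methylbut-2-en-1-yl)-4-(triisopropylsilyloxy)phenyl]-3-(4-methoxyphenyl)-2-(triethylsilyloxy)propan-1-one
Conditions: cyclic hydrogen phosphite (R*O)2P(O)H of (R,R)-tetrakis(2-fluorophenyl)-TADDOL (15 mol %), n-BuLi (14 mol %), THF, −40 to 0 °C; 11 (1.5 equiv) added slowly
Reagents that add atoms: none
Why: The lithium phosphite (R*O)2POLi adds through phosphorus to the carbonyl of 9, and a [1,2]-Brook shift of the triethylsilyl group from carbon to oxygen gives a benzylic α-silyloxy phosphonate carbanion, the acyl anion equivalent of ring A. This carbanion adds to the formyl carbon of 11 and forms the C(=O)–C(α) bond; a 1,4 oxygen-to-oxygen silyl transfer and collapse of the resulting α-oxido phosphonate then expel the phosphite and release 12. The closest known reaction type is the metallophosphite-catalysed enantioselective cross silyl benzoin of aryl acylsilanes with aldehydes. No ring is closed. The single new stereocentre C(α) is set under catalyst control, the TADDOL backbone with its 2-fluorophenyl groups differentiating the two faces of the aldehyde as the phosphonate carbanion approaches, and the antipode is chosen for S. The step needs chemoselectivity in the choice of acyl donor, and the substrate secures it: only 9 carries the silyl group that makes the Brook shift possible, so the ketone ends on the ring A side, while addition of the phosphite to 11 is reversible and unproductive. Enolisation of 11 is countered by keeping n-BuLi below the phosphite loading so that no free alkyllithium remains, by low temperature and by slow addition. The carbinol leaves the cycle as its triethylsilyl ether, which blocks retro-benzoin cleavage and racemisation by enolisation.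

Step 9
Reactants: 12 (S)-1-[2-methoxy-5-(3-methylbut-2-en-1-yl)-4-(triisopropylsilyloxy)phenyl]-3-(4-methoxyphenyl)-2-(triethylsilyloxy)propan-1-one
Product: 13 Lespeflorin C4, (S)-2-hydroxy-1-[4-hydroxy-2-methoxy-5-(3-methylbut-2-en-1-yl)phenyl]-3-(4-methoxyphenyl)propan-1-one
Conditions: TBAF (3 equiv), AcOH (3 equiv), THF, 0 °C to rt
Reagents that add atoms: none
Why: Fluoride cleaves both the secondary triethylsilyl ether and the aryl triisopropylsilyl ether; acetic acid buffers the alkoxide and phenoxide so that the α-ketol should neither racemise nor undergo a ketol shift, and the absence of strong acid prevents closure of the ortho-prenyl phenol to a chroman. The S centre is not involved.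

Compound list

1 | 4-hydroxy-2-methoxybenzaldehyde | COc1cc(O)ccc1C=O | starting material
2 | 4-hydroxy-5-iodo-2-methoxybenzaldehyde | COc1cc(O)c(I)cc1C=O | intermediate
3 | 5-iodo-2-methoxy-4-(triisopropylsilyloxy)benzaldehyde | COc1cc(O[Si](C(C)C)(C(C)C)C(C)C)c(I)cc1C=O | intermediate
4 | tributyl(3-methylbut-2-en-1-yl)stannane | CCCC[Sn](CCCC)(CCCC)CC=C(C)C | starting material
5 | 2-methoxy-5-(3-methylbut-2-en-1-yl)-4-(triisopropylsilyloxy)benzaldehyde | COc1cc(O[Si](C(C)C)(C(C)C)C(C)C)c(CC=C(C)C)cc1C=O | intermediate
6 | 2-[2-methoxy-5-(3-methylbut-2-en-1-yl)-4-(triisopropylsilyloxy)phenyl]-1,3-dithiane | COc1cc(O[Si](C(C)C)(C(C)C)C(C)C)c(CC=C(C)C)cc1C1SCCCS1 | intermediate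
7 | {2-[2-methoxy-5-(3-methylbut-2-en-1-yl)-4-(triisopropylsilyloxy)phenyl]-1,3-dithian-2-yl}lithium | COc1cc(O[Si](C(C)C)(C(C)C)C(C)C)c(CC=C(C)C)cc1C1([Li])SCCCS1 | intermediate
8 | triethyl{2-[2-methoxy-5-(3-methylbut-2-en-1-yl)-4-(triisopropylsilyloxy)phenyl]-1,3-dithian-2-yl}silane | COc1cc(O[Si](C(C)C)(C(C)C)C(C)C)c(CC=C(C)C)cc1C1([Si](CC)(CC)CC)SCCCS1 | intermediate
9 | [2-methoxy-5-(3-methylbut-2-en-1-yl)-4-(triisopropylsilyloxy)phenyl](triethylsilyl)methanone | COc1cc(O[Si](C(C)C)(C(C)C)C(C)C)c(CC=C(C)C)cc1C(=O)[Si](CC)(CC)CC | intermediate
10 | 2-(4-methoxyphenyl)ethanol | COc1ccc(CCO)cc1 | starting material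
11 | 2-(4-methoxyphenyl)acetaldehyde | COc1ccc(CC=O)cc1 | intermediate
12 | (S)-1-[2-methoxy-5-(3-methylbut-2-en-1-yl)-4-(triisopropylsilyloxy)phenyl]-3-(4-methoxyphenyl)-2-(triethylsilyloxy)propan-1-one | COc1ccc(C[C@H](O[Si](CC)(CC)CC)C(=O)c2cc(CC=C(C)C)c(O[Si](C(C)C)(C(C)C)C(C)C)cc2OC)cc1 | intermediate
13 | Lespeflorin C4, (S)-2-hydroxy-1-[4-hydroxy-2-methoxy-5-(3-methylbut-2-en-1-yl)phenyl]-3-(4-methoxyphenyl)propan-1-one | COc1ccc(C[C@H](O)C(=O)c2cc(CC=C(C)C)c(O)cc2OC)cc1 | target

Total step count: 9 steps. Longest linear sequence: 8 steps (steps 1 to 6, then 8 and 9); step 7 is a one-step branch.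

Steps least certain to work

Step 8 (key step). Most likely to go wrong: proton transfer from the acidic α-CH2 of 11 to the phosphonate carbanion or to the lithium phosphite, which would stall the cycle and start aldol condensation of 11. In addition, the ortho-methoxy group and the electron-rich ring of 9 may slow phosphite addition and the Brook shift, and facial discrimination on a flexible aliphatic aldehyde may be weaker than on aryl aldehydes. The fallback sets out from 6 and comes back to the route at 13.
- 6 is lithiated as in step 5 to 7, which is alkylated with 1-(2-bromoethyl)-4-methoxybenzene F1 (commercial; THF, −78 °C to rt) to give 2-[2-methoxy-5-(3-methylbut-2-en-1-yl)-4-(triisopropylsilyloxy)phenyl]-2-[2-(4-methoxyphenyl)ethyl]-1,3-dithiane F2.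
- Hydrolysis with MeI/CaCO3 as in step 6 gives the ketone 1-[2-methoxy-5-(3-methylbut-2-en-1-yl)-4-(triisopropylsilyloxy)phenyl]-3-(4-methoxyphenyl)propan-1-one F3.
- NaHMDS in THF at −78 °C forms the sodium (Z)-enolate of that ketone F4. It is oxidised by the antipode of (camphorsulfonyl)oxaziridine that delivers S and quenched with aqueous NH4Cl, to give (S)-2-hydroxy-1-[2-methoxy-5-(3-methylbut-2-en-1-yl)-4-(triisopropylsilyloxy)phenyl]-3-(4-methoxyphenyl)propan-1-one F5.
- Buffered fluoride as in step 9 then gives 13.

Step 6. Most likely to go wrong: sluggish or incomplete unmasking of the crowded 2-aryl-2-silyl dithiane, with loss of the acylsilane on prolonged heating, or attack on the prenyl olefin if a stronger thiophile has to be used. The same detour also bypasses a failed C-silylation in step 5. The fallback sets out from 5 and comes back at 9.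
- Copper-catalysed 1,2-addition of the silyl group of triethyl(4,4,5,5-tetramethyl-1,3,2-dioxaborolan-2-yl)silane to the aldehyde (CuCl, NaOt-Bu, 1,3-bis(2,6-diisopropylphenyl)imidazolium chloride, THF with MeOH as proton source) gives racemic [2-methoxy-5-(3-methylbut-2-en-1-yl)-4-(triisopropylsilyloxy)phenyl](triethylsilyl)methanol F6.
- Swern oxidation of this α-silyl carbinol gives 9.

Step 3. Most likely to go wrong: transfer of the prenyl group with allylic transposition, giving the 1,1-dimethylallyl isomer, or reduction of the C–I bond, because transmetalation next to the bulky silyl ether is slow. The fallback sets out from 3 and comes back at 5.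
- Stille coupling with allyltributylstannane (Pd(PPh3)4, DMF, 90 °C), where transposition is degenerate, gives 5-allyl-2-methoxy-4-(triisopropylsilyloxy)benzaldehyde F7.
- Olefin cross-metathesis with excess 2-methylbut-2-ene (second-generation Grubbs catalyst, CH2Cl2, 40 °C) converts the allyl group into the prenyl group of 5.

Step 1. Most likely to go wrong: imperfect site selection, with some iodination at C3 or double iodination of the activated ring. The fallback sets out from 1 and comes back at 3.
- The phenol is silylated first (TIPSCl, imidazole, DMF) to 2-methoxy-4-(triisopropylsilyloxy)benzaldehyde F8. The bulky silyl ether closes C3 completely and leaves the methoxy group to direct para.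
- Iodination with I2 and CF3CO2Ag in CHCl3 at 0 °C then gives 3.

## Further compounds

F1 | step 8 | 1-(2-bromoethyl)-4-methoxybenzene | COc1ccc(CCBr)cc1
F2 | step 8 | 2-[2-methoxy-5-(3-methylbut-2-en-1-yl)-4-(triisopropylsilyloxy)phenyl]-2-[2-(4-methoxyphenyl)ethyl]-1,3-dithiane | COc1ccc(CCC2(c3cc(CC=C(C)C)c(O[Si](C(C)C)(C(C)C)C(C)C)cc3OC)SCCCS2)cc1
F3 | step 8 | 1-[2-methoxy-5-(3-methylbut-2-en-1-yl)-4-(triisopropylsilyloxy)phenyl]-3-(4-methoxyphenyl)propan-1-one | COc1ccc(CCC(=O)c2cc(CC=C(C)C)c(O[Si](C(C)C)(C(C)C)C(C)C)cc2OC)cc1
F4 | step 8 | sodium (Z)-1-[2-methoxy-5-(3-methylbut-2-en-1-yl)-4-(triisopropylsilyloxy)phenyl]-3-(4-methoxyphenyl)prop-1-en-1-olate | COc1ccc(C/C=C(\[O-])c2cc(CC=C(C)C)c(O[Si](C(C)C)(C(C)C)C(C)C)cc2OC)cc1.[Na+]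
F5 | step 8 | (S)-2-hydroxy-1-[2-methoxy-5-(3-methylbut-2-en-1-yl)-4-(triisopropylsilyloxy)phenyl]-3-(4-methoxyphenyl)propan-1-one | COc1ccc(C[C@H](O)C(=O)c2cc(CC=C(C)C)c(O[Si](C(C)C)(C(C)C)C(C)C)cc2OC)cc1
F6 | step 6 | [2-methoxy-5-(3-methylbut-2-en-1-yl)-4-(triisopropylsilyloxy)phenyl](triethylsilyl)methanol (racemic) | COc1cc(O[Si](C(C)C)(C(C)C)C(C)C)c(CC=C(C)C)cc1C(O)[Si](CC)(CC)CC
F7 | step 3 | 5-allyl-2-methoxy-4-(triisopropylsilyloxy)benzaldehyde | COc1cc(O[Si](C(C)C)(C(C)C)C(C)C)c(CC=C)cc1C=O
F8 | step 1 | 2-methoxy-4-(triisopropylsilyloxy)benzaldehyde | COc1cc(O[Si](C(C)C)(C(C)C)C(C)C)ccc1C=O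
A1 | alternative 1 | (3Z)-1,1-dimethoxy-7-methyl-3-(trimethylsilyloxy)octa-1,3,6-triene | COC(OC)=C/C(O[Si](C)(C)C)=C/CC=C(C)C
A2 | alternative 1 | (S)-4-(tert-butyldimethylsilyloxy)-5-(4-methoxyphenyl)pent-1-yn-3-one | C#CC(=O)[C@@H](O[Si](C)(C)C(C)(C)C)Cc1ccc(OC)cc1
A3 | alternative 1 | (S)-2-(tert-butyldimethylsilyloxy)-1-[4-hydroxy-2-methoxy-5-(3-methylbut-2-en-1-yl)phenyl]-3-(4-methoxyphenyl)propan-1-one | COc1ccc(C[C@H](O[Si](C)(C)C(C)(C)C)C(=O)c2cc(CC=C(C)C)c(O)cc2OC)cc1
A4 | alternative 2 | [4-bromo-5-methoxy-2-(3-methylbut-2-en-1-yl)phenoxy](tert-butyl)dimethylsilane | COc1cc(O[Si](C)(C)C(C)(C)C)c(CC=C(C)C)cc1Br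
A5 | alternative 2 | [4-(tert-butyldimethylsilyloxy)-2-methoxy-5-(3-methylbut-2-en-1-yl)phenyl]lithium | COc1cc(O[Si](C)(C)C(C)(C)C)c(CC=C(C)C)cc1[Li]
A6 | alternative 2 | (S)-2-(tert-butyldimethylsilyloxy)-N-methoxy-3-(4-methoxyphenyl)-N-methylpropanamide | CON(C)C(=O)[C@@H](O[Si](C)(C)C(C)(C)C)Cc1ccc(OC)cc1
A7 | alternative 2 | (S)-2-(tert-butyldimethylsilyloxy)-1-[4-(tert-butyldimethylsilyloxy)-2-methoxy-5-(3-methylbut-2-en-1-yl)phenyl]-3-(4-methoxyphenyl)propan-1-one | COc1ccc(C[C@H](O[Si](C)(C)C(C)(C)C)C(=O)c2cc(CC=C(C)C)c(O[Si](C)(C)C(C)(C)C)cc2OC)cc1
A8 | alternative 3 | 1-[4-(tert-butyldimethylsilyloxy)-2-methoxy-5-(3-methylbut-2-en-1-yl)phenyl]-3-(4-methoxyphenyl)propan-1-one | COc1ccc(CCC(=O)c2cc(CC=C(C)C)c(O[Si](C)(C)C(C)(C)C)cc2OC)cc1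
A9 | alternative 3 | sodium (Z)-1-[4-(tert-butyldimethylsilyloxy)-2-methoxy-5-(3-methylbut-2-en-1-yl)phenyl]-3-(4-methoxyphenyl)prop-1-en-1-olate | COc1ccc(C/C=C(\[O-])c2cc(CC=C(C)C)c(O[Si](C)(C)C(C)(C)C)cc2OC)cc1.[Na+]
A10 | alternative 3 | (S)-1-[4-(tert-butyldimethylsilyloxy)-2-methoxy-5-(3-methylbut-2-en-1-yl)phenyl]-2-hydroxy-3-(4-methoxyphenyl)propan-1-one | COc1ccc(C[C@H](O)C(=O)c2cc(CC=C(C)C)c(O[Si](C)(C)C(C)(C)C)cc2OC)cc1
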